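**Retrosynthetic overview**
1. Target (erythro, 7S,8R) ⇐ desilylation and enoate reduction of a bis-silylated erythro methyl sinapate ether.
2. Erythro C7 ⇐ Mitsunobu inversion of the threo (7R,8R) benzylic alcohol, because a syn aldol gives the threo series.
3. C7–C8 bond ⇐ Evans syn aldol of an N-(aryloxyacetyl)-(S)-4-benzyloxazolidinone boron enolate with 4-O-TIPS-syringaldehyde; the auxiliary is removed reductively to give C9–OH.
4. Imide ⇐ syringaldehyde by O-alkylation with tert-butyl bromoacetate, Wittig olefination to the E-enoate, ester acidolysis and N-acylation.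
5. No ring is formed: both arene rings come from syringaldehyde.

Assumption: lignan numbering is used (C7 = benzylic carbinol carbon, C8 = aryloxy-bearing carbon, C9 = CH2O); protecting and activating reagents bought as such are named on the reagent or conditions line and not numbered.

**Step 1**
Reactants: 1 syringaldehyde; 2 tert-butyl bromoacetate
Product: 3 tert-butyl 2-(4-formyl-2,6-dimethoxyphenoxy)acetate
Conditions: K2CO3, DMF, 60 °C
Reagents that add atoms: none
Why: Williamson ether synthesis; the phenoxide displaces bromide from the activated α-bromo ester and the aldehyde is inert to carbonate.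

**Step 2**
Reactants: 3 tert-butyl 2-(4-formyl-2,6-dimethoxyphenoxy)acetate; 4 methyl (triphenylphosphoranylidene)acetate
Product: 5 methyl (E)-3-[4-(2-tert-butoxy-2-oxoethoxy)-3,5-dimethoxyphenyl]prop-2-enoate
Conditions: toluene, 90 °C
Reagents that add atoms: none
Why: Wittig olefination with a stabilised ylide gives the E-enoate (typically >95:5, purified by crystallisation) under neutral conditions that leave the tert-butyl ester alone.

**Step 3**
Reactants: 5 methyl (E)-3-[4-(2-tert-butoxy-2-oxoethoxy)-3,5-dimethoxyphenyl]prop-2-enoate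
Product: 6 2-{2,6-dimethoxy-4-[(E)-3-methoxy-3-oxoprop-1-en-1-yl]phenoxy}acetic acid
Conditions: TFA, CH2Cl2, 0 °C to rt
Reagents that add atoms: none
Why: Acidolysis of the tert-butyl ester (loss of isobutene) is selective over the methyl enoate and the aryl methyl ethers.

**Step 4**
Reactants: 6 2-{2,6-dimethoxy-4-[(E)-3-methoxy-3-oxoprop-1-en-1-yl]phenoxy}acetic acid; 7 (S)-4-benzyloxazolidin-2-one
Product: 9 (S)-4-benzyl-3-(2-{2,6-dimethoxy-4-[(E)-3-methoxy-3-oxoprop-1-en-1-yl]phenoxy}acetyl)oxazolidin-2-one, via mixed pivalic anhydride 8 (not isolated)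
Conditions: PivCl, Et3N, THF, −20 °C; then 7, LiCl, −20 °C to rt
Reagents that add atoms: none
Why: Mixed-anhydride N-acylation; the LiCl/Et3N-activated oxazolidinone attacks the unhindered aryloxyacetyl carbonyl and not the pivaloyl one, with no strong base needed.

**Step 5**
Reactants: 1 syringaldehyde
Product: 10 3,5-dimethoxy-4-(triisopropylsilyloxy)benzaldehyde
Conditions: TIPSCl, imidazole, DMF, rt
Reagents that add atoms: triisopropylsilyl chloride, CC(C)[Si](Cl)(C(C)C)C(C)C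
Why: Phenol silylation; the TIPS ether survives Lewis acid, hydride, Mitsunobu and mild methanolysis and is removed by fluoride at the end.

**Step 6**
Reactants: 9 (S)-4-benzyl-3-(2-{2,6-dimethoxy-4-[(E)-3-methoxy-3-oxoprop-1-en-1-yl]phenoxy}acetyl)oxazolidin-2-one; 10 3,5-dimethoxy-4-(triisopropylsilyloxy)benzaldehyde
Product: 13 (S)-4-benzyl-3-[(2S,3R)-2-{2,6-dimethoxy-4-[(E)-3-methoxy-3-oxoprop-1-en-1-yl]phenoxy}-3-hydroxy-3-[3,5-dimethoxy-4-(triisopropylsilyloxy)phenyl]propanoyl]oxazolidin-2-one, via dibutylboron Z-enolate 11 (not isolated), via O-dibutylboryl aldolate 12 (not isolated)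
Conditions: Bu2BOTf, iPr2NEt, CH2Cl2, −78 to 0 °C; 10, −78 to 0 °C; then pH 7 buffer, MeOH, 30% H2O2, 0 °C
Reagents that add atoms: none
Why: Evans syn aldol; the Z-boron enolate reacts through a Zimmerman–Traxler chair on the face opposite the auxiliary benzyl group, giving the 2,3-syn adduct (2S,3R), which corresponds to 7R,8R (threo) after reduction.

**Step 7**
Reactants: 13 the syn aldol adduct
Product: 14 methyl (E)-3-[4-({(1R,2R)-1,3-dihydroxy-1-[3,5-dimethoxy-4-(triisopropylsilyloxy)phenyl]propan-2-yl}oxy)-3,5-dimethoxyphenyl]prop-2-enoate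
Conditions: NaBH4, THF/H2O (4:1), 0 °C to rt
Reagents that add atoms: none
Why: Reductive cleavage of the N-acyloxazolidinone with borohydride gives the primary alcohol without retro-aldol or epimerisation; the methyl enoate is not reduced and the auxiliary is recovered.

**Step 8**
Reactants: 14 the threo 1,3-diol
Product: 15 methyl (E)-3-[4-({(1R,2R)-3-[(tert-butyldimethylsilyl)oxy]-1-hydroxy-1-[3,5-dimethoxy-4-(triisopropylsilyloxy)phenyl]propan-2-yl}oxy)-3,5-dimethoxyphenyl]prop-2-enoate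
Conditions: TBSCl (1.1 equiv), imidazole, CH2Cl2, 0 °C
Reagents that add atoms: tert-butyldimethylsilyl chloride, CC(C)(C)[Si](C)(C)Cl
Why: Selective silylation of the primary over the hindered secondary benzylic hydroxyl leaves only C7–OH free for inversion.

**Step 9**
Reactants: 15 the threo mono-TBS ether
Product: 16 (1S,2R)-3-[(tert-butyldimethylsilyl)oxy]-2-{2,6-dimethoxy-4-[(E)-3-methoxy-3-oxoprop-1-en-1-yl]phenoxy}-1-[3,5-dimethoxy-4-(triisopropylsilyloxy)phenyl]propyl 4-nitrobenzoate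
Conditions: 4-nitrobenzoic acid, PPh3, DIAD, THF, 0 °C to rt
Reagents that add atoms: 4-nitrobenzoic acid, O=C(O)c1ccc(cc1)[N+](=O)[O-]
Why: Mitsunobu reaction; SN2 displacement of the alkoxyphosphonium by the acidic carboxylate inverts C7 (R to S), turning threo into erythro while C8 is untouched.

**Step 10**
Reactants: 16 the erythro 4-nitrobenzoate
Product: 17 methyl (E)-3-[4-({(1S,2R)-3-[(tert-butyldimethylsilyl)oxy]-1-hydroxy-1-[3,5-dimethoxy-4-(triisopropylsilyloxy)phenyl]propan-2-yl}oxy)-3,5-dimethoxyphenyl]prop-2-enoate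
Conditions: K2CO3 (0.3 equiv), MeOH/THF, 0 °C
Reagents that add atoms: none
Why: Base-catalysed transesterification removes the activated nitrobenzoate with retention at C7; exchange at the methyl enoate is degenerate and the hindered aryl TIPS and alkyl TBS ethers stay on.

**Step 11**
Reactants: 17 the erythro alcohol
Product: 18 (1S,2R)-3-[(tert-butyldimethylsilyl)oxy]-2-{4-[(E)-3-hydroxyprop-1-en-1-yl]-2,6-dimethoxyphenoxy}-1-[3,5-dimethoxy-4-(triisopropylsilyloxy)phenyl]propan-1-ol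
Conditions: DIBAL-H (5 equiv), CH2Cl2, −78 °C; Rochelle salt work-up
Reagents that add atoms: none
Why: DIBAL-H 1,2-reduction of the enoate gives the E-allylic alcohol without touching the alkene, the silyl ethers or the stereocentres.

**Step 12**
Reactants: 18 the bis-silyl triol
Product: 19 (1S,2R)-1-(4-hydroxy-3,5-dimethoxyphenyl)-2-{4-[(E)-3-hydroxyprop-1-en-1-yl]-2,6-dimethoxyphenoxy}propane-1,3-diol (target; 7S,8R)
Conditions: TBAF, AcOH, THF, 0 °C to rt
Reagents that add atoms: none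
Why: Fluoride desilylation removes both silyl groups; the acetic acid buffer prevents phenoxide-driven quinone methide formation, so C7 is not scrambled.

**Compound list**
1 | syringaldehyde (4-hydroxy-3,5-dimethoxybenzaldehyde) | COc1cc(C=O)cc(OC)c1O | starting material
2 | tert-butyl bromoacetate | CC(C)(C)OC(=O)CBr | starting material
3 | tert-butyl 2-(4-formyl-2,6-dimethoxyphenoxy)acetate | COc1cc(C=O)cc(OC)c1OCC(=O)OC(C)(C)C | intermediate
4 | methyl (triphenylphosphoranylidene)acetate | COC(=O)C=P(c1ccccc1)(c1ccccc1)c1ccccc1 | starting material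
5 | methyl (E)-3-[4-(2-tert-butoxy-2-oxoethoxy)-3,5-dimethoxyphenyl]prop-2-enoate | COC(=O)/C=C/c1cc(OC)c(OCC(=O)OC(C)(C)C)c(OC)c1 | intermediate
6 | 2-{2,6-dimethoxy-4-[(E)-3-methoxy-3-oxoprop-1-en-1-yl]phenoxy}acetic acid | COC(=O)/C=C/c1cc(OC)c(OCC(=O)O)c(OC)c1 | intermediate
7 | (S)-4-benzyloxazolidin-2-one | O=C1N[C@@H](Cc2ccccc2)CO1 | starting material
8 | mixed pivalic anhydride of 6 (not isolated) | COC(=O)/C=C/c1cc(OC)c(OCC(=O)OC(=O)C(C)(C)C)c(OC)c1 | intermediate
9 | (S)-4-benzyl-3-(2-{2,6-dimethoxy-4-[(E)-3-methoxy-3-oxoprop-1-en-1-yl]phenoxy}acetyl)oxazolidin-2-one | COC(=O)/C=C/c1cc(OC)c(OCC(=O)N2[C@@H](Cc3ccccc3)COC2=O)c(OC)c1 | intermediate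
10 | 3,5-dimethoxy-4-(triisopropylsilyloxy)benzaldehyde | COc1cc(C=O)cc(OC)c1O[Si](C(C)C)(C(C)C)C(C)C | intermediate
11 | dibutylboron Z-enolate of 9 (not isolated) | CCCCB(CCCC)O/C(=C\Oc1c(OC)cc(/C=C/C(=O)OC)cc1OC)N1[C@@H](Cc2ccccc2)COC1=O | intermediate
12 | O-dibutylboryl aldolate of 13 (not isolated) | O=C(N1[C@@H](Cc2ccccc2)COC1=O)[C@@H](Oc1c(OC)cc(/C=C/C(=O)OC)cc1OC)[C@H](OB(CCCC)CCCC)c1cc(OC)c(O[Si](C(C)C)(C(C)C)C(C)C)c(OC)c1 | intermediate
13 | (S)-4-benzyl-3-[(2S,3R)-2-{2,6-dimethoxy-4-[(E)-3-methoxy-3-oxoprop-1-en-1-yl]phenoxy}-3-hydroxy-3-[3,5-dimethoxy-4-(triisopropylsilyloxy)phenyl]propanoyl]oxazolidin-2-one (syn aldol) | O=C(N1[C@@H](Cc2ccccc2)COC1=O)[C@@H](Oc1c(OC)cc(/C=C/C(=O)OC)cc1OC)[C@H](O)c1cc(OC)c(O[Si](C(C)C)(C(C)C)C(C)C)c(OC)c1 | intermediate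
14 | methyl (E)-3-[4-({(1R,2R)-1,3-dihydroxy-1-[3,5-dimethoxy-4-(triisopropylsilyloxy)phenyl]propan-2-yl}oxy)-3,5-dimethoxyphenyl]prop-2-enoate (threo) | OC[C@@H](Oc1c(OC)cc(/C=C/C(=O)OC)cc1OC)[C@H](O)c1cc(OC)c(O[Si](C(C)C)(C(C)C)C(C)C)c(OC)c1 | intermediate
15 | methyl (E)-3-[4-({(1R,2R)-3-[(tert-butyldimethylsilyl)oxy]-1-hydroxy-1-[3,5-dimethoxy-4-(triisopropylsilyloxy)phenyl]propan-2-yl}oxy)-3,5-dimethoxyphenyl]prop-2-enoate (threo) | CC(C)(C)[Si](C)(C)OC[C@@H](Oc1c(OC)cc(/C=C/C(=O)OC)cc1OC)[C@H](O)c1cc(OC)c(O[Si](C(C)C)(C(C)C)C(C)C)c(OC)c1 | intermediate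
16 | (1S,2R)-3-[(tert-butyldimethylsilyl)oxy]-2-{2,6-dimethoxy-4-[(E)-3-methoxy-3-oxoprop-1-en-1-yl]phenoxy}-1-[3,5-dimethoxy-4-(triisopropylsilyloxy)phenyl]propyl 4-nitrobenzoate (erythro) | CC(C)(C)[Si](C)(C)OC[C@@H](Oc1c(OC)cc(/C=C/C(=O)OC)cc1OC)[C@@H](OC(=O)c1ccc(cc1)[N+](=O)[O-])c1cc(OC)c(O[Si](C(C)C)(C(C)C)C(C)C)c(OC)c1 | intermediate
17 | methyl (E)-3-[4-({(1S,2R)-3-[(tert-butyldimethylsilyl)oxy]-1-hydroxy-1-[3,5-dimethoxy-4-(triisopropylsilyloxy)phenyl]propan-2-yl}oxy)-3,5-dimethoxyphenyl]prop-2-enoate (erythro) | CC(C)(C)[Si](C)(C)OC[C@@H](Oc1c(OC)cc(/C=C/C(=O)OC)cc1OC)[C@@H](O)c1cc(OC)c(O[Si](C(C)C)(C(C)C)C(C)C)c(OC)c1 | intermediate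
18 | (1S,2R)-3-[(tert-butyldimethylsilyl)oxy]-2-{4-[(E)-3-hydroxyprop-1-en-1-yl]-2,6-dimethoxyphenoxy}-1-[3,5-dimethoxy-4-(triisopropylsilyloxy)phenyl]propan-1-ol | CC(C)(C)[Si](C)(C)OC[C@@H](Oc1c(OC)cc(/C=C/CO)cc1OC)[C@@H](O)c1cc(OC)c(O[Si](C(C)C)(C(C)C)C(C)C)c(OC)c1 | intermediate
19 | (1S,2R)-1-(4-hydroxy-3,5-dimethoxyphenyl)-2-{4-[(E)-3-hydroxyprop-1-en-1-yl]-2,6-dimethoxyphenoxy}propane-1,3-diol (7S,8R; erythro) | OC[C@@H](Oc1c(OC)cc(/C=C/CO)cc1OC)[C@@H](O)c1cc(OC)c(O)c(OC)c1 | target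

**Totals**
Total step count: 12. Longest linear sequence: 11 steps (steps 1–4 and 6–12; step 5 is a one-step branch).

**Three steps most likely to fail**

Step 9 (Mitsunobu inversion). The benzylic centre carries an oxygenated arene, so partial SN1 ionisation (retention) or elimination could erode the erythro purity. The fallback sets out from 15 and comes back at 17, bypassing 16. Oxidise C7–OH with Dess–Martin periodinane (NaHCO3, CH2Cl2) to the ketone methyl (E)-3-[4-({(2R)-3-[(tert-butyldimethylsilyl)oxy]-1-[3,5-dimethoxy-4-(triisopropylsilyloxy)phenyl]-1-oxopropan-2-yl}oxy)-3,5-dimethoxyphenyl]prop-2-enoate F1. Then reduce under chelation control with Zn(BH4)2 (Et2O, −30 °C). Zinc bridges the ketone and the α-aryloxy oxygen, and hydride enters from the hydrogen side of C8, giving the anti (erythro) alcohol 17. Any minor threo alcohol is 15 and is separated and recycled. The enoate is inert to Zn(BH4)2 at this temperature; the ketone must be kept cold and base-free to avoid C8 epimerisation.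

Step 6 (Evans aldol). The enoate and the many ether oxygens of 9 may sequester Bu2BOTf or lower conversion. The fallback sets out from 7 and 10 and comes back at 13; it carries a bromide through the aldol and installs the enoate afterwards.
- Commercial 4-bromo-2,6-dimethoxyphenol is O-alkylated with bromoacetic acid (NaOH, H2O, reflux) to 2-(4-bromo-2,6-dimethoxyphenoxy)acetic acid F2.
- PivCl/Et3N converts F2 into its mixed pivalic anhydride F3, which acylates 7 (LiCl) to give (S)-4-benzyl-3-[2-(4-bromo-2,6-dimethoxyphenoxy)acetyl]oxazolidin-2-one F4.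
- Bu2BOTf/iPr2NEt gives the dibutylboron Z-enolate F5, which adds to 10 to give the O-dibutylboryl aldolate F6.
- Oxidative work-up releases (S)-4-benzyl-3-[(2S,3R)-2-(4-bromo-2,6-dimethoxyphenoxy)-3-hydroxy-3-[3,5-dimethoxy-4-(triisopropylsilyloxy)phenyl]propanoyl]oxazolidin-2-one F7.
- A mild Heck reaction of F7 with methyl acrylate (Pd2(dba)3, P(t-Bu)3·HBF4, Cy2NMe, dioxane, 40–60 °C) installs the E-enoate and gives 13.

Step 10 (methanolysis of the nitrobenzoate). If carbonate/methanol also cleaves the aryl TIPS ether, the phenoxide would expel the C7 ester as a quinone methide and scramble C7. The fallback sets out from 16 and comes back at 18, bypassing 17. Treat 16 directly with DIBAL-H (6 equiv, CH2Cl2, −78 °C), which cleaves the nitrobenzoate reductively and reduces the enoate in one non-basic operation. This fallback makes no new compound (F0).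

**Further compounds**
F1 | step 9 | methyl (E)-3-[4-({(2R)-3-[(tert-butyldimethylsilyl)oxy]-1-[3,5-dimethoxy-4-(triisopropylsilyloxy)phenyl]-1-oxopropan-2-yl}oxy)-3,5-dimethoxyphenyl]prop-2-enoate | CC(C)(C)[Si](C)(C)OC[C@@H](Oc1c(OC)cc(/C=C/C(=O)OC)cc1OC)C(=O)c1cc(OC)c(O[Si](C(C)C)(C(C)C)C(C)C)c(OC)c1
F2 | step 6 | 2-(4-bromo-2,6-dimethoxyphenoxy)acetic acid | COc1cc(Br)cc(OC)c1OCC(=O)O
F3 | step 6 | mixed pivalic anhydride of F2 | COc1cc(Br)cc(OC)c1OCC(=O)OC(=O)C(C)(C)C
F4 | step 6 | (S)-4-benzyl-3-[2-(4-bromo-2,6-dimethoxyphenoxy)acetyl]oxazolidin-2-one | COc1cc(Br)cc(OC)c1OCC(=O)N1[C@@H](Cc2ccccc2)COC1=O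
F5 | step 6 | dibutylboron Z-enolate of F4 | CCCCB(CCCC)O/C(=C\Oc1c(OC)cc(Br)cc1OC)N1[C@@H](Cc2ccccc2)COC1=O
F6 | step 6 | O-dibutylboryl aldolate of F7 | O=C(N1[C@@H](Cc2ccccc2)COC1=O)[C@@H](Oc1c(OC)cc(Br)cc1OC)[C@H](OB(CCCC)CCCC)c1cc(OC)c(O[Si](C(C)C)(C(C)C)C(C)C)c(OC)c1
F7 | step 6 | (S)-4-benzyl-3-[(2S,3R)-2-(4-bromo-2,6-dimethoxyphenoxy)-3-hydroxy-3-[3,5-dimethoxy-4-(triisopropylsilyloxy)phenyl]propanoyl]oxazolidin-2-one | O=C(N1[C@@H](Cc2ccccc2)COC1=O)[C@@H](Oc1c(OC)cc(Br)cc1OC)[C@H](O)c1cc(OC)c(O[Si](C(C)C)(C(C)C)C(C)C)c(OC)c1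
F0 | step 10 | none | none
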